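**Known runs.** A small charge of partner, 0.70 M against 2 M of substrate, gives 23.1% target at the first reading of the noon run, and each later reading stands lower.

| flask | substrate | partner | temperature | remark | time |
|---|---|---|---|---|---|
| noon | 2 M | 0.70 M | 30 °C | run made earlier |  |
| autumn | 2 M | 1 M | 65 °C | run made earlier |  |
| dawn | 3 M | 1.4 M | 30 °C | run made earlier |  |
| north-east | 2.0 M | 1.40 M | 35 °C |  | 2.5 min |
| east | 2.0 M | 1.40 M | 65 °C |  | 2.5 min |
| north-west | 2.0 M | 1.40 M | 95 °C |  | 2.5 min |

| noon: time / min | noon: target / % | autumn: time / s | autumn: target / % | dawn: time / min | dawn: target / % |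
|---|---|---|---|---|---|
| 0.667 | 23.1 | 10.0 | 6.1 | 0.667 | 26.2 |
| 1.33 | 21.0 | 12.0 | 4.8 | 1.33 | 22.6 |
| 2.00 | 18.8 | 20.0 | 3.4 | 2.00 | 19.8 |
| 2.50 | 16.8 | 30.0 | 1.7 | 2.50 | 17.2 |

(scatter of a reading: 0.5 percentage points)

- steps that have been proposed: substrate + partner <-> target + released group; partner + target -> over-reaction product; partner -> decomposed reagent

1. the flask with the highest amount of target, in percent of the substrate charged ("all alike" if they lie within 1.5 percentage points) (north-east / east / north-west / all alike)
2. final target, as a percentage of the substrate charged, in north-east
3. final target, as a percentage of the substrate charged, in east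
4. final target, as a percentage of the substrate charged, in north-west

**The rise.** In the dawn run the target climbs on average 0.393 /min of the substrate charged up to 0.667 min. It stands at 26.2% there and at 22.6% at the next reading, so the knee lies before 1.33 min.

**The tail.** Past the knee each run is read as a pseudo-first-order fall, the logarithm of first reading over last divided by the time between them. This gives 0.174 /min for noon, 0.230 /min for dawn and 3.83 /min for autumn. Noon to autumn, with somewhat more partner in autumn, makes the constant double for every 7.84 K of heating.

Dawn's constant, which has north-east's partner but more substrate, is carried up to 35 °C. The fall constant of north-east is then 0.357 /min, the net fraction of the standing target by which the curve sinks per minute. Starting from dawn's first reading, the curve reaches 13.6% at 2.5 min.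

East's tail, run on from autumn's last reading, reaches <0.001%. North-west is hotter and is reckoned lower still.

**The forecast.** It names north-east, with 13%, 0.2% and 0.2%, on the ground “Decay of about 0.3–0.4 per min over 2.5 min leaves about 13%”. That starts from a peak, whereas the reckoning above starts from a reading.

**The flask.** North-east holds 13.8% target, against 0% in east and 0% in north-west.

    substrate + partner ⇌ target + released group (K = 0.750, k = 0.120 /M/s, Ea = 43.0 kJ/mol, ΔH = −51.0 kJ/mol)
    partner + target → over-reaction product (k = 0.0110 /M/s, Ea = 57.0 kJ/mol)
    partner → decomposed reagent (k = 0.0130 /s, Ea = 89.0 kJ/mol)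
    (constants at 35 °C)

North-east stands on its falling tail, with 21.0% at 1.25 min and 13.8% at 2.50 min. That is a fall of 0.336 /min, beside the carried 0.357 /min. Heated to 40 °C with the same charges, the constant becomes 0.556 /min, which puts that neighbour at 9.46%, and the neighbour holds 7.94%.

The numbers in the tables were generated by integration for substances that don't exist; the scatter is artificial.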